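**Retrosynthetic overview**
1. The target is a (+)-epi-α-bisabolol core (ring CH R, neighbouring carbinol S) with four late oxygen functions; both acetates, the C11 carbinol and the C9=C10 double bond are added after the core exists.
2. Ring CH2OAc comes from the ring methyl (epoxide, exocyclic allylic alcohol, allylic acetate shift); the side chain comes from the prenyl end (allylic oxidation, asymmetric epoxidation, selenoxide transposition).
3. The core comes from acyclic, achiral (2E,6E)-farnesyl diphosphate: a sesquiterpene cyclase closes the only ring between the allylic ring CH2 (C1) and the ring CH (C6) and adds water at C7, setting both core stereocentres in one operation.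
4. Enabling feature: in the cyclohexene, the CH2–CH=C unit (C1–C2=C3) and the ring CH (C6) with its exocyclic tertiary carbinol (C7) are an allyl cation and a trisubstituted double bond placed 1,5 in a farnesyl chain, so the ring is a water-trapped bisabolyl cation.
5. Ring order: one ring only, formed in step 3.

Key step: step 3

Remark: farnesane numbering is used throughout (C1 = CH2O carbon, C15 = methyl on C3, C14 = methyl on C7, C12 = E-methyl of the chain end).
Assumption: the (+)-epi-α-bisabolol delivered by the Lippia dulcis synthase is taken to be the (6R,7S) isomer (the hernandulcin series), which is the configuration of the target at its ring CH and the neighbouring carbinol.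

Step 1
Reactants: 1 (2E,6E)-farnesol
Product: 2 (2E,6E)-farnesyl chloride
Conditions: NCS, Me2S, CH2Cl2, −30 → 0 °C
Reagents that add atoms: N-chlorosuccinimide, O=C1CCC(=O)N1Cl
Why: Corey–Kim chlorination activates the alcohol as an alkoxysulfonium ion that chloride displaces by SN2 under neutral conditions, so the allylic system should neither transpose nor lose its E geometry.

Step 2
Reactants: 2 (2E,6E)-farnesyl chloride
Product: 3 (2E,6E)-farnesyl diphosphate triammonium salt
Conditions: (nBu4N)3HP2O7, MeCN, rt; then Dowex 50W-X8 (NH4+ form), NH4HCO3 (25 mM), iPrOH/H2O; cellulose chromatography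
Reagents that add atoms: tris(tetrabutylammonium) hydrogen diphosphate, CCCC[N+](CCCC)(CCCC)CCCC.CCCC[N+](CCCC)(CCCC)CCCC.CCCC[N+](CCCC)(CCCC)CCCC.OP(=O)([O-])OP(=O)([O-])[O-]; ammonium hydrogencarbonate, [NH4+].OC([O-])=O
Why: SN2 diphosphorylation of the primary allylic chloride by the naked diphosphate anion, followed by cation exchange to the water-soluble ammonium salt that the enzyme accepts.

Step 3
Reactants: 3 (2E,6E)-farnesyl diphosphate triammonium salt
Product: 5 (+)-epi-α-bisabolol, via (3R)-nerolidyl diphosphate 4 (not isolated)
Conditions: recombinant (+)-epi-α-bisabolol synthase (Lippia dulcis enzyme, a sesquiterpene cyclase, His6-tagged, purified from E. coli), HEPES (25 mM, pH 7.5), MgCl2 (10 mM), DTT, glycerol, pentane overlay, 30 °C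
Reagents that add atoms: water, O
Why: The cyclase binds the diphosphate on its magnesium cluster and ionises it; syn return of diphosphate at C3 gives (3R)-nerolidyl diphosphate 4, whose C2–C3 single bond lets the chain turn cisoid, and re-ionisation with anti attack of C1 on the C6=C7 double bond gives the (6R)-bisabolyl cation, which an active-site water quenches at C7. The closest known reaction is this enzyme's own conversion of farnesyl diphosphate into (+)-epi-α-bisabolol, the reaction of the α-bisabolol-synthase class of terpene cyclases. The cyclohexene closes as a 6-exo-trig cation–olefin cyclisation with respect to the C6=C7 double bond: C7 stays outside the ring as the tertiary cation and the allyl unit is left as the endocyclic C2=C3 double bond. The ring CH (C6) should be set R by the anti, endo fold that the active site imposes on the (3R)-tertiary diphosphate, and the carbinol carbon (C7) S by delivery of water to one face of the cation held in that fold. The step needs 1,6-closure over 1,10- or 1,11-closure and water capture over proton loss to bisabolenes; both are secured by the active-site contour of a synthase whose native product is this alcohol, and the pentane layer removes the product as it forms.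

Step 4
Reactants: 5 (+)-epi-α-bisabolol
Product: 6 C7 triethylsilyl ether of 5
Conditions: TESOTf, 2,6-lutidine, CH2Cl2, −78 → 0 °C
Reagents that add atoms: triethylsilyl trifluoromethanesulfonate, CC[Si](CC)(CC)OS(=O)(=O)C(F)(F)F
Why: Silyl triflate silylation of the hindered tertiary alcohol; the ether is needed because a free C7 hydroxyl would open the later 10,11- and 2,3-epoxides to cyclic ethers (the bisabolol-oxide pathway).

Step 5
Reactants: 6 C7 triethylsilyl ether of 5
Product: 7 (10E)-12-hydroxy derivative of 6
Conditions: SeO2 (0.3 equiv), tBuOOH (70% aq., 3 equiv), salicylic acid (0.1 equiv), CH2Cl2, 0 °C → rt, stopped before complete conversion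
Reagents that add atoms: tert-butyl hydroperoxide, CC(C)(C)OO
Why: Riley-type allylic oxidation (ene reaction, then [2,3]-shift) with catalytic SeO2 hydroxylates the E-methyl of the trisubstituted prenyl end, while the ring olefin, whose ene step would have to take a ring CH2 hydrogen, should react more slowly.

Step 6
Reactants: 7 (10E)-12-hydroxy derivative of 6
Product: 8 (10S,11S)-10,11-epoxy-12-ol
Conditions: Ti(OiPr)4 (0.1 equiv), L-(+)-diethyl tartrate (0.12 equiv), tBuOOH (anhydrous, in decane), 4 Å molecular sieves, CH2Cl2, −20 °C
Reagents that add atoms: tert-butyl hydroperoxide, CC(C)(C)OO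
Why: Katsuki–Sharpless asymmetric epoxidation acts only on the allylic alcohol (the ring olefin is not touched), and with L-(+)-tartrate an (E)-2-methyl-2-alken-1-ol should give the (2S,3S)-epoxy alcohol, which fixes C11.

Step 7
Reactants: 8 (10S,11S)-10,11-epoxy-12-ol
Product: 11 (9E,11R)-9-ene-11,12-diol, via hydroxy selenide 9 (not isolated), via selenoxide 10 (not isolated)
Conditions: (PhSe)2, NaBH4, EtOH, rt → 50 °C; then THF, 30% H2O2, 0 °C → rt
Reagents that add atoms: none
Why: Epoxide-to-allylic-alcohol transposition through selenium: benzeneselenolate opens the epoxide by SN2 at the less substituted C10 so that C11 keeps its configuration, and the selenoxide undergoes syn-elimination away from the carbinol carbon to the E-C9=C10 double bond.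

Step 8
Reactants: 11 (9E,11R)-9-ene-11,12-diol
Product: 12 ring 2,3-epoxide of 11 (both epoxide diastereomers)
Conditions: mCPBA (1.05 equiv), NaHCO3, CH2Cl2, −20 → 0 °C
Reagents that add atoms: 3-chloroperbenzoic acid, OOC(=O)c1cccc(Cl)c1
Why: Prilezhaev epoxidation should be faster at the electron-rich trisubstituted ring olefin than at the 1,2-disubstituted olefin next to the carbinol; both epoxide diastereomers are carried on because the two new centres are erased in steps 9 and 11.

Step 9
Reactants: 12 ring 2,3-epoxide of 11
Product: 13 ring C2 alcohol with exocyclic C3=C15 methylene (both C2 epimers)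
Conditions: lithium 2,2,6,6-tetramethylpiperidide, Et2AlCl (gives Et2AlTMP, 5 equiv), toluene, 0 °C → rt
Reagents that add atoms: none
Why: Aluminium-amide rearrangement of an epoxide to an allylic alcohol: the amide bound to the epoxide oxygen removes a proton syn from the least hindered neighbouring carbon, which in a 1-methylcyclohexene oxide is the methyl group, while the two free hydroxyls are carried as aluminium alkoxides.

Step 10
Reactants: 13 ring C2 alcohol with exocyclic methylene
Product: 14 C2,C12-diacetate
Conditions: Ac2O (2.5 equiv), pyridine, DMAP (0.05 equiv), CH2Cl2, 0 °C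
Reagents that add atoms: acetic anhydride, CC(=O)OC(C)=O
Why: DMAP-catalysed acyl transfer esterifies the primary C12 and the secondary allylic C2 hydroxyl; the tertiary C11 hydroxyl and the silyl ether should not react at 0 °C.

Step 11
Reactants: 14 C2,C12-diacetate
Product: 15 C15-acetate with endocyclic C2=C3 double bond (silyl ether of the target)
Conditions: Pd(PPh3)4 (5 mol %), THF, 50 °C
Reagents that add atoms: none
Why: Tsuji–Trost ionisation of the secondary allylic acetate by zerovalent palladium gives a π-allyl complex that takes acetate back at its unhindered CH2 end; the 1,3-shift is driven by the change from an exocyclic 1,1-disubstituted to an endocyclic trisubstituted double bond, erases the C2 centre and leaves the non-allylic C12 acetate alone.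

Step 12
Reactants: 15 silyl ether of the target
Product: 16 target
Conditions: HF·pyridine, pyridine, THF, 0 °C → rt
Reagents that add atoms: none
Why: Fluoride cleavage of the triethylsilyl ether under pyridine-buffered conditions should free the C7 carbinol without touching the two acetates or ionising the allylic tertiary alcohol.

**Compound list**
1 | (2E,6E)-3,7,11-trimethyldodeca-2,6,10-trien-1-ol, (2E,6E)-farnesol | CC(C)=CCC/C(C)=C/CC/C(C)=C/CO | starting material
2 | (2E,6E)-1-chloro-3,7,11-trimethyldodeca-2,6,10-triene | CC(C)=CCC/C(C)=C/CC/C(C)=C/CCl | intermediate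
3 | triammonium (2E,6E)-3,7,11-trimethyldodeca-2,6,10-trien-1-yl diphosphate | CC(C)=CCC/C(C)=C/CC/C(C)=C/COP(=O)([O-])OP(=O)([O-])[O-].[NH4+].[NH4+].[NH4+] | intermediate
4 | (3R,6E)-3,7,11-trimethyldodeca-1,6,10-trien-3-yl diphosphate, enzyme-bound (counter-ions written as ammonium) | C=C[C@@](C)(CC/C=C(\C)CCC=C(C)C)OP(=O)([O-])OP(=O)([O-])[O-].[NH4+].[NH4+].[NH4+] | intermediate
5 | (2S)-6-methyl-2-[(1R)-4-methylcyclohex-3-en-1-yl]hept-5-en-2-ol, (+)-epi-α-bisabolol | CC1=CC[C@H]([C@@](C)(O)CCC=C(C)C)CC1 | intermediate
6 | triethyl{[(2S)-6-methyl-2-[(1R)-4-methylcyclohex-3-en-1-yl]hept-5-en-2-yl]oxy}silane | CC1=CC[C@H]([C@@](C)(O[Si](CC)(CC)CC)CCC=C(C)C)CC1 | intermediate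
7 | (2E,6S)-2-methyl-6-[(1R)-4-methylcyclohex-3-en-1-yl]-6-(triethylsilyloxy)hept-2-en-1-ol | CC1=CC[C@H]([C@@](C)(O[Si](CC)(CC)CC)CC/C=C(\C)CO)CC1 | intermediate
8 | [(2S,3S)-2-methyl-3-[(3S)-3-[(1R)-4-methylcyclohex-3-en-1-yl]-3-(triethylsilyloxy)butyl]oxiran-2-yl]methanol | CC1=CC[C@H]([C@@](C)(O[Si](CC)(CC)CC)CC[C@@H]2O[C@@]2(C)CO)CC1 | intermediate
9 | (2S,3R,6S)-2-methyl-6-[(1R)-4-methylcyclohex-3-en-1-yl]-3-(phenylselanyl)-6-(triethylsilyloxy)heptane-1,2-diol | CC1=CC[C@H]([C@@](C)(O[Si](CC)(CC)CC)CC[C@@H]([Se]c2ccccc2)[C@@](C)(O)CO)CC1 | intermediate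
10 | Se-oxide of 9 (configuration at selenium open) | CC1=CC[C@H]([C@@](C)(O[Si](CC)(CC)CC)CC[C@@H]([Se](=O)c2ccccc2)[C@@](C)(O)CO)CC1 | intermediate
11 | (2R,3E,6S)-2-methyl-6-[(1R)-4-methylcyclohex-3-en-1-yl]-6-(triethylsilyloxy)hept-3-ene-1,2-diol | CC1=CC[C@H]([C@@](C)(O[Si](CC)(CC)CC)C/C=C/[C@@](C)(O)CO)CC1 | intermediate
12 | (2R,3E,6S)-2-methyl-6-[(3R)-6-methyl-7-oxabicyclo[4.1.0]heptan-3-yl]-6-(triethylsilyloxy)hept-3-ene-1,2-diol, both epoxide diastereomers (epoxide centres left open) | CC12OC1C[C@H]([C@@](C)(O[Si](CC)(CC)CC)C/C=C/[C@@](C)(O)CO)CC2 | intermediate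
13 | (2R,3E,6S)-6-[(1R)-3-hydroxy-4-methylidenecyclohexyl]-2-methyl-6-(triethylsilyloxy)hept-3-ene-1,2-diol, both epimers at the ring carbinol | C=C1C(O)C[C@H]([C@@](C)(O[Si](CC)(CC)CC)C/C=C/[C@@](C)(O)CO)CC1 | intermediate
14 | (2R,3E,6S)-6-[(1R)-3-acetoxy-4-methylidenecyclohexyl]-2-hydroxy-2-methyl-6-(triethylsilyloxy)hept-3-en-1-yl acetate, both epimers at the ring acetoxy carbon | C=C1C(OC(C)=O)C[C@H]([C@@](C)(O[Si](CC)(CC)CC)C/C=C/[C@@](C)(O)COC(C)=O)CC1 | intermediate
15 | [(4R)-4-[(2S,4E,6R)-7-acetoxy-6-hydroxy-6-methyl-2-(triethylsilyloxy)hept-4-en-2-yl]cyclohex-1-en-1-yl]methyl acetate | CC(=O)OCC1=CC[C@H]([C@@](C)(O[Si](CC)(CC)CC)C/C=C/[C@@](C)(O)COC(C)=O)CC1 | intermediate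
16 | [(4R)-4-[(2S,4E,6R)-7-acetoxy-2,6-dihydroxy-6-methylhept-4-en-2-yl]cyclohex-1-en-1-yl]methyl acetate | CC(=O)OCC1=CC[C@H]([C@@](C)(O)C/C=C/[C@@](C)(O)COC(C)=O)CC1 | target

Total step count: 12. Longest linear sequence: 12 steps (from 1).

**Steps most likely to fail**

Step 9. The amide base may be consumed or misdirected by the two aluminium alkoxides, or proton removal may take place at the ring CH2 instead of the methyl group. The fallback replaces base-mediated syn-elimination by Lewis-acid ring opening with protection in the same flask. It sets out from 12: TMSOTf (excess) and 2,6-lutidine in toluene at −78 °C silylate the free hydroxyls and open the epoxide at its tertiary carbon, and DBU then removes a methyl proton, giving the tris(trimethylsilyl) ether F1. K2CO3 in MeOH at 0 °C removes the three trimethylsilyl groups, keeps the tertiary triethylsilyl ether, and comes back to the route at 13.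

Step 5. Allylic oxidation may also occur at the ring olefin, and the alcohol may be oxidised further to the enal. The fallback replaces C–H oxidation by olefin cross-metathesis and sets out from 6. Methacrolein (excess) with the second-generation Grubbs catalyst (5 mol %) in CH2Cl2 at 40 °C exchanges the isopropylidene end for the (E)-2-methyl enal F2; the trisubstituted ring olefin is inert to metathesis. Luche reduction (NaBH4, CeCl3·7H2O, MeOH, 0 °C) comes back to the route at 7.

Step 11. The π-allyl complex may lose a β-hydrogen to give a diene, or the acetate return may stop short of full equilibration. The fallback moves the oxygen through an allylic bromide and sets out from 13. Ac2O (1 equiv) with 2,4,6-collidine in CH2Cl2 at −40 °C acetylates only the primary hydroxyl, giving the C12 monoacetate F3. Corey–Kim bromination (NBS, Me2S, CH2Cl2, −20 → 0 °C, then LiBr) acts on the secondary allylic alcohol only and, after allylic equilibration, gives the rearranged primary allylic bromide F4. CsOAc in DMF at rt displaces the bromide and comes back to the route at 15.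

**Further compounds**
F1 | step 9 | tris(trimethylsilyl) ether of 13 (ring C2–O, C11–O and C12–O silylated; C7 triethylsilyl ether kept; both C2 epimers) | C=C1C(O[Si](C)(C)C)C[C@H]([C@@](C)(O[Si](CC)(CC)CC)C/C=C/[C@@](C)(O[Si](C)(C)C)CO[Si](C)(C)C)CC1
F2 | step 5 | (2E,6S)-2-methyl-6-[(1R)-4-methylcyclohex-3-en-1-yl]-6-(triethylsilyloxy)hept-2-enal | CC1=CC[C@H]([C@@](C)(O[Si](CC)(CC)CC)CC/C=C(\C)C=O)CC1
F3 | step 11 | (2R,3E,6S)-2-hydroxy-6-[(1R)-3-hydroxy-4-methylidenecyclohexyl]-2-methyl-6-(triethylsilyloxy)hept-3-en-1-yl acetate (both ring-carbinol epimers) | C=C1C(O)C[C@H]([C@@](C)(O[Si](CC)(CC)CC)C/C=C/[C@@](C)(O)COC(C)=O)CC1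
F4 | step 11 | (2R,3E,6S)-6-[(1R)-4-(bromomethyl)cyclohex-3-en-1-yl]-2-hydroxy-2-methyl-6-(triethylsilyloxy)hept-3-en-1-yl acetate | BrCC1=CC[C@H]([C@@](C)(O[Si](CC)(CC)CC)C/C=C/[C@@](C)(O)COC(C)=O)CC1
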